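## Structural features

The target is a phenylcoumaran neolignan. Benzene ring A is fused through C3a and C7a to dihydrofuran ring B (O1, C2, C3); C2 carries a 4-hydroxy-3,5-dimethoxyphenyl group (ring C), C3 a hydroxymethyl group, C7 a methoxy group and C5 an (E)-propenoic acid. C2 and C3 are adjacent stereocentres. CIP analysis of the SMILES gives 2S,3R, and placing the substituents on ring B puts the aryl and hydroxymethyl groups on opposite faces, so this is the trans isomer; the structures of the key-step precursor and product were checked the same way and needed no correction. The fragile elements are the O1–C2 bond (a p-hydroxybenzylic aryl ether that ionizes with acid and opens through a quinone methide on oxidation), the free syringyl phenol, and the cinnamic acid, which rules out hydrogenolysis late in the route. The real difficulty is to fix the absolute configuration of two contiguous centres at this labile benzylic ether while placing four different substituents regiospecifically on ring A (C3a, C5, C7, C7a). Ring A offers the handle: O1 sits on C7a, the carbon side chain on C5 is para to it, and C7, ortho to it, carries a heteroatom. That is the pattern produced when a ketene acetal unit C3a=C7a adds across C6 and C3 of a 3-bromo-2-pyrone-5-carboxylate and the adduct is decarboxylated, so ring A can be built last around a γ-butyrolactone that already holds O1, C2 and C3.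

## Logic of the disconnections

**26 ⇒ 24 (through 25).** Only protecting-group bonds are cut: the aryl O–CH2 acetal bond and the alkyl O–Si bond. With the phenol masked, O1–C2 is an ordinary benzylic ether and the earlier steps run on a robust substrate. The demand is a final unmasking by dilute, alcohol-free acid. For that reason the primary oxygen carries a triisopropylsilyl ether and not a second formaldehyde acetal, which would need forcing acid on the acid-sensitive product.

**24 ⇒ 22.** The Cα=Cβ bond of the propenoic acid on C5 is cut. A Knoevenagel–Doebner condensation forms it with E geometry and gives the free acid directly, so no ester hydrolysis follows. The side chain is reduced to a formyl group; the forward step must tolerate the silyl ether and the acetal, which amine bases do.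

**22 ⇒ 21 ⇒ 20.** No skeletal bond is cut; the oxidation level of the C5 carbon is taken back to the methyl ester that the annulation delivers. The forward steps need a hydride that leaves acetal and silyl ether alone and an oxidant selective for the benzylic alcohol.

**20 ⇒ 19.** The C7–OCH3 bond is exchanged for C7–Br. A bromine on the pyrone raises its electron demand and reinforces the regiochemistry of the annulation, whereas a methoxy group there would do the opposite. The demand is a C–O coupling at a position flanked by O1, under base that the protecting groups and the stereocentres tolerate.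

**19 ⇒ 13 + 16.** The C3a–C4 and C7–C7a bonds are cut, which removes ring A. All four ring A substituents then come from a six-atom heterocycle and a lactone-derived enol derivative, and the two stereocentres are delegated to a monocyclic precursor. The forward step must be regioselective (C3a to the pyrone carbon next to the ring oxygen), must decarboxylate, and must aromatize by loss of the silyloxy group and not of O1.

**16 ⇒ 14.** The C3–Br bond of the pyrone is cut; the forward step is a substitution at the only free nucleophilic ring position.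

**13 ⇒ 12.** The O–Si bond of the ketene acetal is cut, returning C7a to a lactone carbonyl. The demand is O- rather than C-silylation, with a silyl chloride so that the aryl acetal survives.

**12 ⇒ 11 ⇒ 10.** The O–Si bond of the primary ether is cut and the CH2OH carbon is taken back to a carboxyl group, which is what the aldol route provides. The forward steps need reduction of an acid beside a lactone, and protection without alkoxide formation, because the hydroxymethyl lactone can translactonize.

**10 ⇒ 8 ⇒ 5 + 2.** The auxiliary N–acyl bond is cut, then the lactone O–acyl bond and the C–C bond between the two future stereocentres (C2–C3 of the target). A syn-aldol forms that bond and both centres in one step, and lactonization converts syn into trans. The demand is a Z enolate and the (S)-configured auxiliary, which leads to the 2S,3S lactone.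

**5 ⇒ 3 + 4 and 2 ⇒ 1.** An N–acyl bond and an O–CH2 acetal bond are cut, reaching commercial materials.

## Other disconnections considered

**Alternative 1:** The cut is the C2–C3 bond of ring B. The ring A arylacetate, carrying the syringylmethyl group on its ortho oxygen, would be used as the diazo ester A1 (ethyl 2-diazo-2-{2-[3,5-dimethoxy-4-(triisopropylsilyloxy)benzyloxy]-5-(1,3-dioxolan-2-yl)-3-methoxyphenyl}acetate). Rh2(R-PTTL)4 (dirhodium tetrakis[N-phthaloyl-(R)-tert-leucinate]) would generate the carbenoid at C3, which inserts into the benzylic C–H bond of the ether to give the cis ester A2; DBU in the same flask would then epimerize C3 to the trans ester A3.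

- In its favour: ring A arrives with the C7 methoxy group and a masked C5 aldehyde, so no late methoxylation and no ester-to-aldehyde redox are needed. The asymmetric induction is catalytic. Enantioselective 1,5-insertion of aryldiazoacetates into benzylic ether C–H bonds is an established reaction class for exactly this ring system.
- Against it here: the configuration at C2 depends entirely on the match between catalyst and a substrate with a methoxy group flanking the ether oxygen and a very electron-rich benzyl group. A shortfall in enantiomeric purity could not be repaired by separating diastereomers. A diazo compound and a homologated arylacetate must be prepared. The base epimerization of A2 can also proceed by retro-oxa-Michael opening, which would put C2 at risk.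
- Comparison: on structure both plans set both centres. On mechanism the alternative is catalyst-controlled, whereas the chosen plan is auxiliary-controlled and then stereochemically neutral. The alternative is the better plan in closeness of precedent for its key step and in step economy (about four steps from A3 to the target against five from 19). The chosen plan is the better one in predictability and correctability of the absolute configuration.

**Alternative 2:** The cuts are the C2–aryl and C3–CH2 bonds, made across the C2=C3 bond of a benzofuran. Benzofuran A4 (2-(7-methoxy-1-benzofuran-5-yl)-1,3-dioxolane) would be lithiated at C2 and combined with the syringyl pinacol boronate A5 to give the ate complex A6. C3 of A6 would attack a chiral π-allyl complex of divalent palladium (from Pd2(dba)3, a chiral bisphosphine and allyl acetate) while the syringyl group shifts from boron to C2, giving the boronate A7 with aryl and allyl trans.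

- In its favour: it is the most convergent of the four plans, with two C–C bonds and both stereocentres formed in one catalytic step from two flat aromatic pieces. On convergence it is better than the chosen plan.
- Against it here: A7 is not at the substitution state of the target. The boron on C2 must be replaced by hydrogen with retention at a tertiary, ionizable α-oxy benzylic centre. The allyl group has one carbon too many and needs isomerization, oxidative cleavage beside electron-rich arenes, and reduction. Benzofuran-derived ate complexes are less nucleophilic at C3 than the indole analogues for which the enantioselective reaction type is best established, and the new centres lie on the nucleophile, not on the allyl unit.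
- Comparison: the chosen plan delivers the exact carbon skeleton from its key step. On mechanism the two are equal in one respect, since both key steps pair partners not tested together. In step economy the alternative is no better, because the corrective steps cancel the gain of the three-component coupling.

**Alternative 3:** The cut is the O1–C2 bond. The diarylpropanol A8 ((2R)-2-(5-bromo-2-hydroxy-3-methoxyphenyl)-3-(4-hydroxy-3,5-dimethoxyphenyl)propan-1-ol) carries only the future C3 centre. Ag2O would oxidize its syringyl phenol to the para-quinone methide A9, and the ring A phenol would add to the methide carbon (5-exo-trig), closing ring B to the trans bromide A10.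

- In its favour: it is biomimetic and the late intermediates need no protecting groups. Only one centre needs reagent control. A10 is a Heck coupling and at most one hydrolysis away from the target. In step and protecting-group economy it is better than the chosen plan.
- Against it here: the stereocentre of A9 is α to the methide carbon, and tautomerization of the quinone methide to a styrene would erase it. The trans selectivity is substrate bias only. Ag2O must discriminate between two phenols. A10 is itself a p-hydroxybenzylic ether that the oxidant could reopen.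
- Comparison: the alternative forms the most labile bond of the target last, when little else is at stake, which is a real structural advantage. The chosen plan keeps both centres locked in a lactone and never forms a cation or quinone methide next to C3, so it is the safer plan for stereochemical integrity, at the price of a longer route.

Key step: step 9

**Remarks before the steps**

- In the step lines Ar = 3,5-dimethoxy-4-(methoxymethoxy)phenyl; full names are in the compound list.
- Assumption: salts formed by simple proton transfer (lithiated 3, the lithium enolate of 12, carboxylates) and boron or aluminium alkoxides that hydrolyse on work-up are treated as forms of the numbered compounds.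
- Assumption: the transient sp3 centres of 17 and 18 arise as mixtures and are erased in the same step, so their SMILES leave them open; 15 is drawn as one enantiomer of the racemic trans adduct.

Step 1
Reactants: 1 syringaldehyde (4-hydroxy-3,5-dimethoxybenzaldehyde)
Product: 2 3,5-dimethoxy-4-(methoxymethoxy)benzaldehyde (ArCHO)
Conditions: MOMCl, i-Pr2NEt, CH2Cl2, 0 → 25 °C
Reagents that add atoms: chloromethyl methyl ether (MOMCl), COCCl
Why: O-Alkylation of the phenol with the reactive α-chloro ether gives the aryl methoxymethyl acetal; the phenol must be masked before boron enolate and amide base chemistry, and an aryl MOM ether is later removed by dilute acid.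

Step 2
Reactants: 3 (4S)-4-benzyl-1,3-oxazolidin-2-one; 4 methyl 4-chloro-4-oxobutanoate
Product: 5 methyl 4-[(4S)-4-benzyl-2-oxo-1,3-oxazolidin-3-yl]-4-oxobutanoate
Conditions: n-BuLi, THF, −78 °C; then 4, −78 → 0 °C
Reagents that add atoms: none
Why: N-Acylation of the lithiated oxazolidinone by the acid chloride, which is far more electrophilic than the methyl ester at the other end of 4.

Step 3
Reactants: 5 methyl 4-[(4S)-4-benzyl-2-oxo-1,3-oxazolidin-3-yl]-4-oxobutanoate; 2 ArCHO
Product: 8 (4S)-4-benzyl-3-{[(2S,3S)-2-Ar-5-oxooxolan-3-yl]carbonyl}-1,3-oxazolidin-2-one (trans lactone imide), via (Z)-dibutylboron enolate 6 (not isolated), via syn-aldol boron aldolate 7 (not isolated)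
Conditions: Bu2BOTf, i-Pr2NEt, CH2Cl2, 0 °C; 2, −78 → 25 °C; pH 7 buffer, MeOH, 30% H2O2, 0 °C
Reagents that add atoms: none
Why: Evans syn-aldol: soft enolization of the imide (not the ester) gives Z enolate 6, which should add to 2 through a Zimmerman–Traxler chair on the face away from the benzyl group, setting the 2S,3S syn pair of 7. The aldolate oxygen then acylates the γ-methyl ester (5-exo-trig lactonization), and because a syn aldol puts the aryl group and the imide carbonyl on opposite faces of the new ring, 8 should be the trans lactone.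

Step 4
Reactants: 8 trans lactone imide
Product: 10 (2S,3S)-2-Ar-5-oxooxolane-3-carboxylic acid (trans paraconic acid), via peroxy acid 9 (not isolated)
Conditions: LiOH, 30% H2O2, THF/H2O, 0 °C; aq. Na2SO3; 1 M HCl to pH 2
Reagents that add atoms: hydrogen peroxide, OO
Why: Hydroperoxide attacks the exocyclic imide carbonyl selectively and releases auxiliary 3 for recovery, and sulfite reduces peracid 9 to the acid. Any lactone opened by hydroxide would re-close on acidification, and the cold conditions should leave the α-centre of the more stable trans acid untouched.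

Step 5
Reactants: 10 trans paraconic acid
Product: 11 (4R,5S)-5-Ar-4-(hydroxymethyl)oxolan-2-one
Conditions: BH3·SMe2, THF, 0 → 25 °C; MeOH quench
Reagents that add atoms: none
Why: Borane reduces a carboxylic acid through its acyloxyborane much faster than a lactone or an aryl acetal, and the neutral medium avoids alkoxide-induced translactonization. The carbon that bore the carboxyl group changes descriptor from S to R only because CIP priorities change.

Step 6
Reactants: 11 (4R,5S)-5-Ar-4-(hydroxymethyl)oxolan-2-one
Product: 12 (4R,5S)-5-Ar-4-{[(triisopropylsilyl)oxy]methyl}oxolan-2-one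
Conditions: i-Pr3SiCl, imidazole, DMF, 0 → 25 °C
Reagents that add atoms: chlorotriisopropylsilane (TIPSCl), CC(C)[Si](Cl)(C(C)C)C(C)C
Why: Imidazole-promoted silylation of the primary alcohol forms no alkoxide, so the lactone should not isomerize. The TIPS ether withstands LiN(i-Pr)2, hot methoxide, hydride and amine bases yet is cleaved by the same dilute acid as the aryl MOM ether, and a silyl chloride (not a triflate) spares that acetal.

Step 7
Reactants: 12 (4R,5S)-5-Ar-4-{[(triisopropylsilyl)oxy]methyl}oxolan-2-one
Product: 13 tert-butyl{[(4R,5S)-5-Ar-4-{[(triisopropylsilyl)oxy]methyl}-4,5-dihydrofuran-2-yl]oxy}dimethylsilane (silyl ketene acetal)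
Conditions: LiN(i-Pr)2, THF, −78 °C; t-BuMe2SiCl, DMPU, −78 → 0 °C; non-aqueous work-up (pentane, filtration)
Reagents that add atoms: tert-butylchlorodimethylsilane (TBSCl), CC(C)(C)[Si](C)(C)Cl
Why: Kinetic deprotonation at C3 of the lactone, the only position of comparable acidity, followed by O-silylation of the enolate in the presence of DMPU, gives the cyclic silyl ketene acetal. C4 and C5 are not deprotonated, so the trans configuration is kept.

Step 8
Reactants: 14 methyl coumalate (methyl 2-oxo-2H-pyran-5-carboxylate)
Product: 16 methyl 3-bromo-2-oxo-2H-pyran-5-carboxylate, via trans-3,4-dibromide 15 (not isolated)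
Conditions: Br2, CH2Cl2, 0 → 25 °C; then Et3N, 0 °C
Reagents that add atoms: bromine, BrBr
Why: Electrophilic bromination of the 2-pyrone by addition–elimination: C5 is blocked by the ester, Br2 adds across C3=C4, and Et3N removes the acidic C3–H next to the lactone carbonyl with loss of bromide from C4.

Step 9
Reactants: 13 silyl ketene acetal; 16 methyl 3-bromo-2-oxo-2H-pyran-5-carboxylate
Product: 19 methyl (2S,3R)-7-bromo-2-Ar-3-{[(triisopropylsilyl)oxy]methyl}-2,3-dihydro-1-benzofuran-5-carboxylate, via bridged lactone cycloadduct 17 (not isolated), via 7a-silyloxy-3a,7a-dihydrobenzofuran 18 (not isolated)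
Conditions: 16 (1.0 equiv), 13 (1.3 equiv), 2,6-di-tert-butyl-4-methylpyridine (0.2 equiv), PhMe, 25 → 110 °C
Reagents that add atoms: none
Why: The electron-rich cyclic silyl ketene acetal 13 and the electron-poor pyrone 16 are matched partners for an inverse-electron-demand Diels–Alder reaction, the pyrone benzannulation known for coumalates and 3-bromo-2-pyrones with ketene acetals and enol ethers. The nucleophilic β-carbon of 13 (future C3a) should bond to pyrone C6, which is β to the ester and the electrophilic terminus of the dienone, while the acetal carbon (future C7a) bonds to the bromine-bearing C3, possibly in an asynchronous, Michael-like way; this orientation alone places the ester para to O1 and bromine on C7, and both pyrone substituents bias it the same way. Ring A is closed by this intermolecular [4+2] annulation, which forms C3a–C4 and C7–C7a and gives the bridged lactone 17. Heating should drive retro-[4+2] loss of CO2 from 17 to the dihydroarene 18, in which C3a–H and the silyloxy group on C7a are cis at the ring fusion. Aromatization then requires loss of one oxygen from C7a: silanolate is the better nucleofuge and the ring oxygen the better donor, so 18 should ionize to an O1-stabilized arenium ion and lose the C3a proton, giving 19 and silanol, while the hindered pyridine removes traces of acid that would favour protonation and departure of the more basic ring oxygen. No stereocentre is created, because the sp3 centres of 17 and 18 are transient and the face of approach is irrelevant, and C2 and C3 are not touched and keep the configuration of 13. The step therefore needs only regioselectivity and the right choice of leaving group, and both are secured by the polarity of the two partners and by the silyl group.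

Step 10
Reactants: 19 methyl (2S,3R)-7-bromo-2-Ar-3-{[(triisopropylsilyl)oxy]methyl}-2,3-dihydro-1-benzofuran-5-carboxylate
Product: 20 methyl (2S,3R)-2-Ar-7-methoxy-3-{[(triisopropylsilyl)oxy]methyl}-2,3-dihydro-1-benzofuran-5-carboxylate
Conditions: CuI (20 mol%), NaOMe, MeOH/DMF, 100 °C
Reagents that add atoms: sodium methoxide, [Na+].[O-]C
Why: Ullmann-type copper-catalysed methoxylation of an aryl bromide ortho to an ether oxygen, the classical route to guaiacyl and syringyl ethers. Methoxide exchange at the methyl ester is degenerate, the MOM and TIPS ethers are base-stable, and neither stereocentre has an acidic hydrogen.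

Step 11
Reactants: 20 methyl (2S,3R)-2-Ar-7-methoxy-3-{[(triisopropylsilyl)oxy]methyl}-2,3-dihydro-1-benzofuran-5-carboxylate
Product: 21 [(2S,3R)-2-Ar-7-methoxy-3-{[(triisopropylsilyl)oxy]methyl}-2,3-dihydro-1-benzofuran-5-yl]methanol
Conditions: i-Bu2AlH (2.5 equiv), CH2Cl2, −78 → 0 °C; aq. KNaC4H4O6
Reagents that add atoms: none
Why: Hydride reduction of the aryl ester to the benzylic alcohol; acetal, silyl ether and aryl ethers are inert to i-Bu2AlH at low temperature.

Step 12
Reactants: 21 [(2S,3R)-2-Ar-7-methoxy-3-{[(triisopropylsilyl)oxy]methyl}-2,3-dihydro-1-benzofuran-5-yl]methanol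
Product: 22 (2S,3R)-2-Ar-7-methoxy-3-{[(triisopropylsilyl)oxy]methyl}-2,3-dihydro-1-benzofuran-5-carbaldehyde
Conditions: MnO2 (activated, excess), CH2Cl2, 25 °C
Reagents that add atoms: none
Why: MnO2 oxidizes benzylic alcohols selectively to aldehydes under neutral conditions and does not go on to the acid.

Step 13
Reactants: 22 (2S,3R)-2-Ar-7-methoxy-3-{[(triisopropylsilyl)oxy]methyl}-2,3-dihydro-1-benzofuran-5-carbaldehyde
Product: 24 (2E)-3-[(2S,3R)-2-Ar-7-methoxy-3-{[(triisopropylsilyl)oxy]methyl}-2,3-dihydro-1-benzofuran-5-yl]prop-2-enoic acid, via arylidenemalonic acid 23 (not isolated)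
Conditions: CH2(CO2H)2, pyridine, piperidine (cat.), 90 °C
Reagents that add atoms: malonic acid, OC(=O)CC(=O)O
Why: Knoevenagel–Doebner reaction: amine-catalysed condensation gives arylidenemalonic acid 23, whose decarboxylation in hot pyridine should give the E acid (thermodynamic control). The buffered amine medium leaves both protecting groups in place.

Step 14
Reactants: 24 (2E)-3-[(2S,3R)-2-Ar-7-methoxy-3-{[(triisopropylsilyl)oxy]methyl}-2,3-dihydro-1-benzofuran-5-yl]prop-2-enoic acid
Product: 26 (2E)-3-[(2S,3R)-2-(4-hydroxy-3,5-dimethoxyphenyl)-3-(hydroxymethyl)-7-methoxy-2,3-dihydro-1-benzofuran-5-yl]prop-2-enoic acid (target), via phenol silyl ether 25 (not isolated)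
Conditions: 2 M aq. HCl, THF, 40 °C
Reagents that add atoms: none
Why: Acid hydrolysis should remove the hindered, electron-rich aryl MOM acetal first (giving 25) and then the primary TIPS ether; aqueous THF without alcohol avoids esterification of the acid. Should C2 ionize, re-closure would return the more stable trans isomer, since C3 is not affected.

## Compound list

1 | syringaldehyde (4-hydroxy-3,5-dimethoxybenzaldehyde) | COc1cc(C=O)cc(OC)c1O | starting material
2 | 3,5-dimethoxy-4-(methoxymethoxy)benzaldehyde | COCOc1c(OC)cc(C=O)cc1OC | intermediate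
3 | (4S)-4-benzyl-1,3-oxazolidin-2-one | O=C1N[C@@H](Cc2ccccc2)CO1 | starting material
4 | methyl 4-chloro-4-oxobutanoate | COC(=O)CCC(Cl)=O | starting material
5 | methyl 4-[(4S)-4-benzyl-2-oxo-1,3-oxazolidin-3-yl]-4-oxobutanoate | COC(=O)CCC(=O)N1C(=O)OC[C@@H]1Cc1ccccc1 | intermediate
6 | (Z)-dibutylboron enolate of 5: methyl (3Z)-4-[(4S)-4-benzyl-2-oxo-1,3-oxazolidin-3-yl]-4-[(dibutylboranyl)oxy]but-3-enoate | COC(=O)C/C=C(\OB(CCCC)CCCC)N1C(=O)OC[C@@H]1Cc1ccccc1 | intermediate (not isolated)
7 | methyl (3S,4S)-3-{[(4S)-4-benzyl-2-oxo-1,3-oxazolidin-3-yl]carbonyl}-4-[(dibutylboranyl)oxy]-4-[3,5-dimethoxy-4-(methoxymethoxy)phenyl]butanoate (syn-aldol boron aldolate) | COc1cc([C@@H](OB(CCCC)CCCC)[C@H](CC(=O)OC)C(=O)N3C(=O)OC[C@@H]3Cc4ccccc4)cc(OC)c1OCOC | intermediate (not isolated)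
8 | (4S)-4-benzyl-3-{[(2S,3S)-2-[3,5-dimethoxy-4-(methoxymethoxy)phenyl]-5-oxooxolan-3-yl]carbonyl}-1,3-oxazolidin-2-one (trans) | COc1cc([C@H]2OC(=O)C[C@@H]2C(=O)N3C(=O)OC[C@@H]3Cc4ccccc4)cc(OC)c1OCOC | intermediate
9 | (2S,3S)-2-[3,5-dimethoxy-4-(methoxymethoxy)phenyl]-5-oxooxolane-3-carboperoxoic acid | COc1cc([C@H]2OC(=O)C[C@@H]2C(=O)OO)cc(OC)c1OCOC | intermediate (not isolated)
10 | (2S,3S)-2-[3,5-dimethoxy-4-(methoxymethoxy)phenyl]-5-oxooxolane-3-carboxylic acid (trans) | COc1cc([C@H]2OC(=O)C[C@@H]2C(=O)O)cc(OC)c1OCOC | intermediate
11 | (4R,5S)-5-[3,5-dimethoxy-4-(methoxymethoxy)phenyl]-4-(hydroxymethyl)oxolan-2-one (trans) | COc1cc([C@H]2OC(=O)C[C@@H]2CO)cc(OC)c1OCOC | intermediate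
12 | (4R,5S)-5-[3,5-dimethoxy-4-(methoxymethoxy)phenyl]-4-{[(triisopropylsilyl)oxy]methyl}oxolan-2-one (trans) | COc1cc([C@H]2OC(=O)C[C@@H]2CO[Si](C(C)C)(C(C)C)C(C)C)cc(OC)c1OCOC | intermediate
13 | tert-butyl{[(4R,5S)-5-[3,5-dimethoxy-4-(methoxymethoxy)phenyl]-4-{[(triisopropylsilyl)oxy]methyl}-4,5-dihydrofuran-2-yl]oxy}dimethylsilane (trans; key-step precursor) | COc1cc([C@H]2OC(O[Si](C)(C)C(C)(C)C)=C[C@@H]2CO[Si](C(C)C)(C(C)C)C(C)C)cc(OC)c1OCOC | intermediate
14 | methyl coumalate (methyl 2-oxo-2H-pyran-5-carboxylate) | COC(=O)C1=COC(=O)C=C1 | starting material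
15 | methyl trans-3,4-dibromo-2-oxo-3,4-dihydro-2H-pyran-5-carboxylate (racemic, one enantiomer drawn) | COC(=O)C1=COC(=O)[C@H](Br)[C@H]1Br | intermediate (not isolated)
16 | methyl 3-bromo-2-oxo-2H-pyran-5-carboxylate | COC(=O)C1=COC(=O)C(Br)=C1 | intermediate
17 | bridged lactone cycloadduct: 2-oxabicyclo[2.2.2]oct-7-en-3-one with the dihydrofuran ring of 13 fused across C5–C6; C7a (O1 and OSiMe2t-Bu) on the bromine-bearing bridgehead, C3a on the oxygen-bearing bridgehead, CO2Me on the alkene carbon next to the latter; (2S,3R) at the carried centres | COc1cc([C@H]2OC3(O[Si](C)(C)C(C)(C)C)C([C@@H]2CO[Si](C(C)C)(C(C)C)C(C)C)C4OC(=O)C3(Br)C=C4C(=O)OC)cc(OC)c1OCOC | intermediate (not isolated)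
18 | methyl (2S,3R)-7-bromo-7a-[(tert-butyldimethylsilyl)oxy]-2-[3,5-dimethoxy-4-(methoxymethoxy)phenyl]-3-{[(triisopropylsilyl)oxy]methyl}-2,3,3a,7a-tetrahydro-1-benzofuran-5-carboxylate (cis ring fusion) | COc1cc([C@H]2OC3(O[Si](C)(C)C(C)(C)C)C([C@@H]2CO[Si](C(C)C)(C(C)C)C(C)C)C=C(C(=O)OC)C=C3Br)cc(OC)c1OCOC | intermediate (not isolated)
19 | methyl (2S,3R)-7-bromo-2-[3,5-dimethoxy-4-(methoxymethoxy)phenyl]-3-{[(triisopropylsilyl)oxy]methyl}-2,3-dihydro-1-benzofuran-5-carboxylate (trans; key-step product) | COc1cc([C@H]2Oc3c(Br)cc(C(=O)OC)cc3[C@@H]2CO[Si](C(C)C)(C(C)C)C(C)C)cc(OC)c1OCOC | intermediate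
20 | methyl (2S,3R)-2-[3,5-dimethoxy-4-(methoxymethoxy)phenyl]-7-methoxy-3-{[(triisopropylsilyl)oxy]methyl}-2,3-dihydro-1-benzofuran-5-carboxylate | COc1cc([C@H]2Oc3c(OC)cc(C(=O)OC)cc3[C@@H]2CO[Si](C(C)C)(C(C)C)C(C)C)cc(OC)c1OCOC | intermediate
21 | [(2S,3R)-2-[3,5-dimethoxy-4-(methoxymethoxy)phenyl]-7-methoxy-3-{[(triisopropylsilyl)oxy]methyl}-2,3-dihydro-1-benzofuran-5-yl]methanol | COc1cc([C@H]2Oc3c(OC)cc(CO)cc3[C@@H]2CO[Si](C(C)C)(C(C)C)C(C)C)cc(OC)c1OCOC | intermediate
22 | (2S,3R)-2-[3,5-dimethoxy-4-(methoxymethoxy)phenyl]-7-methoxy-3-{[(triisopropylsilyl)oxy]methyl}-2,3-dihydro-1-benzofuran-5-carbaldehyde | COc1cc([C@H]2Oc3c(OC)cc(C=O)cc3[C@@H]2CO[Si](C(C)C)(C(C)C)C(C)C)cc(OC)c1OCOC | intermediate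
23 | 2-{[(2S,3R)-2-[3,5-dimethoxy-4-(methoxymethoxy)phenyl]-7-methoxy-3-{[(triisopropylsilyl)oxy]methyl}-2,3-dihydro-1-benzofuran-5-yl]methylidene}propanedioic acid | COc1cc([C@H]2Oc3c(OC)cc(C=C(C(=O)O)C(=O)O)cc3[C@@H]2CO[Si](C(C)C)(C(C)C)C(C)C)cc(OC)c1OCOC | intermediate (not isolated)
24 | (2E)-3-[(2S,3R)-2-[3,5-dimethoxy-4-(methoxymethoxy)phenyl]-7-methoxy-3-{[(triisopropylsilyl)oxy]methyl}-2,3-dihydro-1-benzofuran-5-yl]prop-2-enoic acid | COc1cc([C@H]2Oc3c(OC)cc(/C=C/C(=O)O)cc3[C@@H]2CO[Si](C(C)C)(C(C)C)C(C)C)cc(OC)c1OCOC | intermediate
25 | (2E)-3-[(2S,3R)-2-(4-hydroxy-3,5-dimethoxyphenyl)-7-methoxy-3-{[(triisopropylsilyl)oxy]methyl}-2,3-dihydro-1-benzofuran-5-yl]prop-2-enoic acid | COc1cc([C@H]2Oc3c(OC)cc(/C=C/C(=O)O)cc3[C@@H]2CO[Si](C(C)C)(C(C)C)C(C)C)cc(OC)c1O | intermediate (not isolated)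
26 | (2E)-3-[(2S,3R)-2-(4-hydroxy-3,5-dimethoxyphenyl)-3-(hydroxymethyl)-7-methoxy-2,3-dihydro-1-benzofuran-5-yl]prop-2-enoic acid (trans) | COc1cc([C@H]2Oc3c(OC)cc(/C=C/C(=O)O)cc3[C@@H]2CO)cc(OC)c1O | target

## Step count and least certain steps

Total step count: 14 (steps 1–14). Longest linear sequence: 12 steps (1, 3, 4, 5, 6, 7, 9, 10, 11, 12, 13, 14); steps 2 and 8 are side branches.

**Step 9 (key step).** The most likely failure is aromatization with expulsion of the ring oxygen O1 instead of silanol. O1 is the more basic oxygen and lies anti to C3a–H, so traces of acid or an E2-like course could favour it. Hydrolysis of the ketene acetal before cycloaddition is the second concern. The fallback accepts ring opening; it sets out from 13 and 16 and returns at 19. The same cycloaddition and decarboxylation through 17 and 18 would then end in methyl 3-bromo-4-[(tert-butyldimethylsilyl)oxy]-5-[(1S,2R)-1-Ar-1-hydroxy-3-(triisopropylsilyloxy)propan-2-yl]benzoate F1. K2CO3 in MeOH would free the phenol to give methyl 3-bromo-4-hydroxy-5-[(1S,2R)-1-Ar-1-hydroxy-3-(triisopropylsilyloxy)propan-2-yl]benzoate F2. A catalytic sulfonic acid in dry CH2Cl2 (4 Å sieves, 0 °C) would then ionize the electron-rich benzylic alcohol and let the phenol close O1–C2 by SN1 cycloetherification. The trans isomer is expected from the bias of the untouched C3 centre, giving 19.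

**Step 7.** Competing C-silylation of the lactone enolate and hydrolytic loss of the ketene acetal during handling are the likely problems, since 13 cannot be distilled or chromatographed on ordinary silica. The fallback changes the enol derivative; it sets out from 12 and returns at 19. Lawesson's reagent (PhMe, 100 °C) would convert 12 into (4R,5S)-5-Ar-4-{[(triisopropylsilyl)oxy]methyl}oxolane-2-thione F3. LiN(i-Pr)2 then MeI would alkylate the soft sulfur regiospecifically to the ketene O,S-acetal (4R,5S)-5-Ar-2-(methylsulfanyl)-4-{[(triisopropylsilyl)oxy]methyl}-4,5-dihydrofuran F4, which is more robust to moisture. Heated with 16 in PhMe, F4 should pass through the bridged lactone cycloadduct carrying SMe on C7a F5 and the 7a-methylsulfanyl-3a,7a-dihydrobenzofuran F6. Loss of methanethiol from F6, thiolate being a far better leaving group than either oxygen, would give 19.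

**Step 10.** Hydrodebromination and partial cleavage of the ester under hot methoxide are the usual side processes of copper methoxylation, and the bromide is flanked by O1. The fallback replaces direct C–O coupling by borylation, oxidation and methylation; it sets out from 19 and returns at 20. Miyaura borylation (PdCl2(dppf), B2pin2, KOAc, dioxane, 90 °C) would give the pinacol boronate methyl (2S,3R)-2-Ar-7-(4,4,5,5-tetramethyl-1,3,2-dioxaborolan-2-yl)-3-{[(triisopropylsilyl)oxy]methyl}-2,3-dihydro-1-benzofuran-5-carboxylate F7. Oxidation (NaBO3·4H2O, THF/H2O) would give the phenol methyl (2S,3R)-2-Ar-7-hydroxy-3-{[(triisopropylsilyl)oxy]methyl}-2,3-dihydro-1-benzofuran-5-carboxylate F8, and MeI/K2CO3 in acetone would give 20.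

**Step 14.** The risk is incomplete cleavage of the primary TIPS ether at an acid strength that the p-hydroxybenzylic O1–C2 bond tolerates, or, if the acid is pushed, ionization at C2 with loss of formaldehyde from C3. The fallback separates the two unmaskings into orthogonal operations; it sets out from 24 and returns at 26. Bu4NF buffered with AcOH in THF would remove only the silyl group to give (2E)-3-[(2S,3R)-2-Ar-3-(hydroxymethyl)-7-methoxy-2,3-dihydro-1-benzofuran-5-yl]prop-2-enoic acid F9. The remaining aryl MOM acetal, the most labile group in the molecule, would then be removed with 0.5 M aq. HCl in THF at 25 °C to give 26.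

## Further compounds

F1 | step 9 | methyl 3-bromo-4-[(tert-butyldimethylsilyl)oxy]-5-[(1S,2R)-1-[3,5-dimethoxy-4-(methoxymethoxy)phenyl]-1-hydroxy-3-(triisopropylsilyloxy)propan-2-yl]benzoate | COc1cc([C@@H](O)[C@@H](CO[Si](C(C)C)(C(C)C)C(C)C)c2cc(C(=O)OC)cc(Br)c2O[Si](C)(C)C(C)(C)C)cc(OC)c1OCOC
F2 | step 9 | methyl 3-bromo-4-hydroxy-5-[(1S,2R)-1-[3,5-dimethoxy-4-(methoxymethoxy)phenyl]-1-hydroxy-3-(triisopropylsilyloxy)propan-2-yl]benzoate | COc1cc([C@@H](O)[C@@H](CO[Si](C(C)C)(C(C)C)C(C)C)c2cc(C(=O)OC)cc(Br)c2O)cc(OC)c1OCOC
F3 | step 7 | (4R,5S)-5-[3,5-dimethoxy-4-(methoxymethoxy)phenyl]-4-{[(triisopropylsilyl)oxy]methyl}oxolane-2-thione | COc1cc([C@H]2OC(=S)C[C@@H]2CO[Si](C(C)C)(C(C)C)C(C)C)cc(OC)c1OCOC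
F4 | step 7 | (4R,5S)-5-[3,5-dimethoxy-4-(methoxymethoxy)phenyl]-2-(methylsulfanyl)-4-{[(triisopropylsilyl)oxy]methyl}-4,5-dihydrofuran | COc1cc([C@H]2OC(SC)=C[C@@H]2CO[Si](C(C)C)(C(C)C)C(C)C)cc(OC)c1OCOC
F5 | step 7 | bridged lactone cycloadduct of F4 and 16 (as 17, with SMe in place of the silyloxy group on C7a) | COc1cc([C@H]2OC3(SC)C([C@@H]2CO[Si](C(C)C)(C(C)C)C(C)C)C4OC(=O)C3(Br)C=C4C(=O)OC)cc(OC)c1OCOC
F6 | step 7 | methyl (2S,3R)-7-bromo-2-[3,5-dimethoxy-4-(methoxymethoxy)phenyl]-7a-(methylsulfanyl)-3-{[(triisopropylsilyl)oxy]methyl}-2,3,3a,7a-tetrahydro-1-benzofuran-5-carboxylate | COc1cc([C@H]2OC3(SC)C([C@@H]2CO[Si](C(C)C)(C(C)C)C(C)C)C=C(C(=O)OC)C=C3Br)cc(OC)c1OCOC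
F7 | step 10 | methyl (2S,3R)-2-[3,5-dimethoxy-4-(methoxymethoxy)phenyl]-7-(4,4,5,5-tetramethyl-1,3,2-dioxaborolan-2-yl)-3-{[(triisopropylsilyl)oxy]methyl}-2,3-dihydro-1-benzofuran-5-carboxylate | COc1cc([C@H]2Oc3c(B4OC(C)(C)C(C)(C)O4)cc(C(=O)OC)cc3[C@@H]2CO[Si](C(C)C)(C(C)C)C(C)C)cc(OC)c1OCOC
F8 | step 10 | methyl (2S,3R)-2-[3,5-dimethoxy-4-(methoxymethoxy)phenyl]-7-hydroxy-3-{[(triisopropylsilyl)oxy]methyl}-2,3-dihydro-1-benzofuran-5-carboxylate | COc1cc([C@H]2Oc3c(O)cc(C(=O)OC)cc3[C@@H]2CO[Si](C(C)C)(C(C)C)C(C)C)cc(OC)c1OCOC
F9 | step 14 | (2E)-3-[(2S,3R)-2-[3,5-dimethoxy-4-(methoxymethoxy)phenyl]-3-(hydroxymethyl)-7-methoxy-2,3-dihydro-1-benzofuran-5-yl]prop-2-enoic acid | COc1cc([C@H]2Oc3c(OC)cc(/C=C/C(=O)O)cc3[C@@H]2CO)cc(OC)c1OCOC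
A1 | alternative 1 | ethyl 2-diazo-2-{2-[3,5-dimethoxy-4-(triisopropylsilyloxy)benzyloxy]-5-(1,3-dioxolan-2-yl)-3-methoxyphenyl}acetate | CCOC(=O)C(=[N+]=[N-])c1cc(C2OCCO2)cc(OC)c1OCc1cc(OC)c(O[Si](C(C)C)(C(C)C)C(C)C)c(OC)c1
A2 | alternative 1 | ethyl (2S,3R)-cis-2-[3,5-dimethoxy-4-(triisopropylsilyloxy)phenyl]-5-(1,3-dioxolan-2-yl)-7-methoxy-2,3-dihydrobenzofuran-3-carboxylate | COc1cc([C@H]2Oc3c(OC)cc(C4OCCO4)cc3[C@H]2C(=O)OCC)cc(OC)c1O[Si](C(C)C)(C(C)C)C(C)C
A3 | alternative 1 | ethyl (2S,3S)-trans-2-[3,5-dimethoxy-4-(triisopropylsilyloxy)phenyl]-5-(1,3-dioxolan-2-yl)-7-methoxy-2,3-dihydrobenzofuran-3-carboxylate | COc1cc([C@H]2Oc3c(OC)cc(C4OCCO4)cc3[C@@H]2C(=O)OCC)cc(OC)c1O[Si](C(C)C)(C(C)C)C(C)C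
A4 | alternative 2 | 2-(7-methoxy-1-benzofuran-5-yl)-1,3-dioxolane | COc1cc(C2OCCO2)cc2ccoc12
A5 | alternative 2 | 2-[3,5-dimethoxy-4-(triisopropylsilyloxy)phenyl]-4,4,5,5-tetramethyl-1,3,2-dioxaborolane | COc1cc(B2OC(C)(C)C(C)(C)O2)cc(OC)c1O[Si](C(C)C)(C(C)C)C(C)C
A6 | alternative 2 | lithium [5-(1,3-dioxolan-2-yl)-7-methoxy-1-benzofuran-2-yl][3,5-dimethoxy-4-(triisopropylsilyloxy)phenyl](pinacolato)borate | [Li+].COc1cc(C2OCCO2)cc2cc([B-]3(OC(C)(C)C(C)(C)O3)c3cc(OC)c(O[Si](C(C)C)(C(C)C)C(C)C)c(OC)c3)oc12
A7 | alternative 2 | 2-[(2S,3S)-3-allyl-2-[3,5-dimethoxy-4-(triisopropylsilyloxy)phenyl]-5-(1,3-dioxolan-2-yl)-7-methoxy-2,3-dihydro-1-benzofuran-2-yl]-4,4,5,5-tetramethyl-1,3,2-dioxaborolane (aryl and allyl trans) | COc1cc([C@@]2(B3OC(C)(C)C(C)(C)O3)Oc3c(OC)cc(C4OCCO4)cc3[C@@H]2CC=C)cc(OC)c1O[Si](C(C)C)(C(C)C)C(C)C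
A8 | alternative 3 | (2R)-2-(5-bromo-2-hydroxy-3-methoxyphenyl)-3-(4-hydroxy-3,5-dimethoxyphenyl)propan-1-ol | COc1cc(C[C@@H](CO)c2cc(Br)cc(OC)c2O)cc(OC)c1O
A9 | alternative 3 | 4-[(2R)-2-(5-bromo-2-hydroxy-3-methoxyphenyl)-3-hydroxypropylidene]-2,6-dimethoxycyclohexa-2,5-dien-1-one | COC1=CC(=C[C@@H](CO)c2cc(Br)cc(OC)c2O)C=C(OC)C1=O
A10 | alternative 3 | (2S,3R)-trans-5-bromo-2-(4-hydroxy-3,5-dimethoxyphenyl)-3-(hydroxymethyl)-7-methoxy-2,3-dihydrobenzofuran | COc1cc([C@H]2Oc3c(OC)cc(Br)cc3[C@@H]2CO)cc(OC)c1O
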